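Plan
- Retrosynthesis: ring C is cut at O1-C2 and at C2-C3. This gives a ring A ketone (a 2-hydroxy-3-prenyl-4,6-dioxygenated alpha-alkoxyacetophenone) and a ring B acid (a 3,4-dioxygenated 2,6-diprenylbenzoic acid) whose carboxyl carbon becomes C2.
- Ring B is then cut at C2'-C3' and C1'-C6'. This works because ring B is pentasubstituted: the acyl-bearing C1' lies between the prenyl groups at C2' and C6', C3' and C4' carry neighbouring oxygens, and only C5' carries H. C3'-C4'-C5'-C6' plus the C3' oxygen is therefore a 4-methoxy-2-prenylfuran, and C1'-C2' is a prenyl-substituted alkynoate.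
- Forward order: furan and ynoate are made, ring B arises by cycloaddition and bridge opening, and both O-methyl groups are exchanged for MOM. Ring A is bought as 2,4,6-trihydroxyacetophenone and receives a C-prenyl group, MOM groups and an alpha oxygen.
- Enolate acylation joins the halves. Ring C closes last and under base, so O1 is the oxygen next to the prenyl group (8-prenyl series). All MOM groups are removed at the end.
- Stereochemistry: the target has no stereocentre. The bridgeheads of the cycloadduct and C2 of the 1,3-diketone are transient.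

Key step: step 6

Remark: prenyl stands for 3-methylbut-2-enyl and MOM for methoxymethyl. The target SMILES carries no stereodescriptor, so the hindered C2-C1' axis is left undefined and all chiral intermediates are racemic.

Step 1
Reactants: 1 3-bromofuran
Product: 2 3-methoxyfuran
Conditions: NaOMe, CuBr (10 mol %), MeOH-NMP, 110 °C
Reagents that add atoms: sodium methoxide, [Na+].[O-]C
Why: In this copper-catalysed Ullmann-type ether synthesis, methoxide replaces the bromide at the unactivated beta position, the usual entry to 3-alkoxy five-membered heteroarenes.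

Step 2
Reactants: 2 3-methoxyfuran
Product: 4 (3-methoxyfuran-2-yl)trimethylsilane, via 2-lithio-3-methoxyfuran 3 (not isolated)
Conditions: n-BuLi, THF, -78 → 0 °C; Me3SiCl, -78 °C → rt
Reagents that add atoms: chlorotrimethylsilane, C[Si](C)(C)Cl
Why: In this directed alpha-lithiation, C2 is both alpha to the ring oxygen and ortho to the methoxy group, so it is metalated first and silylation blocks it.

Step 3
Reactants: 4 (3-methoxyfuran-2-yl)trimethylsilane; 5 prenyl bromide (1-bromo-3-methylbut-2-ene)
Product: 7 [3-methoxy-5-(3-methylbut-2-enyl)furan-2-yl]trimethylsilane, via 5-lithio-3-methoxy-2-(trimethylsilyl)furan 6 (not isolated)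
Conditions: n-BuLi, THF, -78 → 0 °C; 5, -78 °C → rt
Reagents that add atoms: none
Why: With C2 blocked, the only free alpha position (C5) is lithiated, and the furyllithium is alkylated at the primary carbon of the allylic bromide in an SN2 reaction.

Step 4
Reactants: 7 [3-methoxy-5-(3-methylbut-2-enyl)furan-2-yl]trimethylsilane
Product: 8 4-methoxy-2-(3-methylbut-2-enyl)furan
Conditions: n-Bu4NF·3H2O, THF, rt
Reagents that add atoms: none
Why: This fluoride-induced protodesilylation releases a furyl anion stabilised by the ring oxygen and the neighbouring methoxy group, and it keeps the medium free of the acid that would hydrolyse the enol ether.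

Step 5
Reactants: 9 methyl propiolate; 5 prenyl bromide
Product: 10 methyl 6-methylhept-5-en-2-ynoate
Conditions: CuI (10 mol %), n-Bu4NI (10 mol %), K2CO3, DMF, 0 °C → rt
Reagents that add atoms: none
Why: In this CuI-catalysed allylic substitution the copper acetylide attacks the primary carbon of the allylic halide, and the mild carbonate base at low temperature limits isomerisation of the skipped enynoate to the allenoate.

Step 6
Reactants: 8 4-methoxy-2-(3-methylbut-2-enyl)furan; 10 methyl 6-methylhept-5-en-2-ynoate
Product: 12 methyl 3-hydroxy-4-methoxy-2,6-bis(3-methylbut-2-enyl)benzoate, via 7-oxanorbornadiene adduct 11 (not isolated)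
Conditions: 8 (1.5 equiv), ZnI2 (20 mol %), BHT (trace), PhMe (concentrated), 70 °C, sealed tube
Reagents that add atoms: none
Why: Furan 8 adds as the 4π component across the ZnI2-activated triple bond of 10 in a concerted but asynchronous intermolecular [4+2] cycloaddition, which closes the six-membered carbocycle of ring B by forming C2'-C3' (furan C5 to ynoate C3) and C1'-C6' (ynoate C2 to furan C2) and gives 11. In 11 the C-O bond at the prenyl-bearing bridgehead ionises, because that tertiary cation is a vinylogous oxocarbenium ion of the enol ether whereas the other bridgehead cation would be cross-conjugated to the methoxy group, and loss of the remaining bridgehead proton leaves the oxygen as the C3' phenol next to the C4' methoxy group. The closest known reaction type is the Diels-Alder reaction of 3-alkoxyfurans with acetylenic esters followed by opening of the 7-oxanorbornadiene to a phenol. The step needs one regiochemistry, and both donors of 8 call for it: the methoxy group makes the unsubstituted C5 the carbon with the largest HOMO coefficient, which pairs with the electrophilic beta carbon of 10 (para rule), and the C2 alkyl group ends up next to the ester (ortho rule). The two bridgehead stereocentres of 11 result from suprafacial addition, are cis by the geometry of the bridge, are racemic and disappear on aromatisation. Aromatisation is irreversible and so drains the reversible furan cycloaddition, while the unactivated prenyl double bonds do not compete as dienophiles and ZnI2 is too mild to close the new phenol onto the C2' prenyl group.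

Step 7
Reactants: 12 methyl 3-hydroxy-4-methoxy-2,6-bis(3-methylbut-2-enyl)benzoate
Product: 13 methyl 4-methoxy-3-(methoxymethoxy)-2,6-bis(3-methylbut-2-enyl)benzoate
Conditions: MOMCl, i-Pr2NEt, CH2Cl2, 0 °C → rt
Reagents that add atoms: chloromethyl methyl ether, COCCl
Why: This O-alkylation (acetal protection) of the phenol is needed because a thiolate cannot demethylate an anisole that carries an ortho phenoxide, since a catecholate dianion would have to leave.

Step 8
Reactants: 13 methyl 4-methoxy-3-(methoxymethoxy)-2,6-bis(3-methylbut-2-enyl)benzoate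
Product: 14 4-hydroxy-3-(methoxymethoxy)-2,6-bis(3-methylbut-2-enyl)benzoic acid
Conditions: NaSEt (6 equiv), DMF, 120-130 °C; then 1 M HCl to pH 3-4, 0 °C
Reagents that add atoms: none
Why: In this thiolate SN2 dealkylation the soft nucleophile attacks both O-methyl carbons, so the ester is cleaved without any attack on its shielded acyl carbon and the aryl methyl ether falls in the same flask, while prenyl and MOM groups tolerate non-acidic nucleophiles.

Step 9
Reactants: 14 4-hydroxy-3-(methoxymethoxy)-2,6-bis(3-methylbut-2-enyl)benzoic acid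
Product: 16 3,4-bis(methoxymethoxy)-2,6-bis(3-methylbut-2-enyl)benzoic acid, via methoxymethyl ester 15 (not isolated)
Conditions: MOMCl (2.5 equiv), i-Pr2NEt, CH2Cl2, 0 °C → rt; then LiOH, THF-MeOH-H2O, rt; 1 M HCl to pH 3-4, 0 °C
Reagents that add atoms: chloromethyl methyl ether, COCCl
Why: MOM protection alkylates phenol and carboxylate alike, and the acyloxymethyl ether is then hydrolysed selectively because it is cleaved at its O-CH2-O carbon with carboxylate as leaving group, so the hindered acyl carbon is not involved and the aryl MOM ethers stay.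

Step 10
Reactants: 17 2,4,6-trihydroxyacetophenone; 5 prenyl bromide
Product: 18 1-[2,4,6-trihydroxy-3-(3-methylbut-2-enyl)phenyl]ethanone
Conditions: KOH (1 equiv), H2O, 0 °C → rt
Reagents that add atoms: none
Why: The ambident acylphloroglucinolate is C-alkylated in water, where the oxygens are solvated, and the two free ring positions are equivalent, so only one mono-C-prenyl isomer can form.

Step 11
Reactants: 18 1-[2,4,6-trihydroxy-3-(3-methylbut-2-enyl)phenyl]ethanone
Product: 19 1-[2-hydroxy-4,6-bis(methoxymethoxy)-3-(3-methylbut-2-enyl)phenyl]ethanone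
Conditions: MOMCl (2.2 equiv), i-Pr2NEt, CH2Cl2, 0 °C
Reagents that add atoms: chloromethyl methyl ether, COCCl
Why: In this selective acetal protection the para hydroxyl and the less hindered ortho hydroxyl react, while the hydroxyl between prenyl and acetyl stays locked in the hydrogen bond to the ketone and is the future O1.

Step 12
Reactants: 19 1-[2-hydroxy-4,6-bis(methoxymethoxy)-3-(3-methylbut-2-enyl)phenyl]ethanone
Product: 20 2-hydroxy-1-[2-hydroxy-4,6-bis(methoxymethoxy)-3-(3-methylbut-2-enyl)phenyl]ethanone
Conditions: KN(SiMe3)2 (2.2 equiv), THF, -78 °C; 2-(phenylsulfonyl)-3-phenyloxaziridine, -78 °C; AcOH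
Reagents that add atoms: 2-(phenylsulfonyl)-3-phenyloxaziridine, O=S(=O)(c1ccccc1)N1OC1c1ccccc1
Why: In this Davis enolate hydroxylation the phenoxide-enolate dianion takes up oxygen at carbon from the N-sulfonyloxaziridine, which does not epoxidise a trisubstituted alkene at -78 °C, and the potassium counterion suppresses addition of the enolate to the sulfonimine.

Step 13
Reactants: 20 2-hydroxy-1-[2-hydroxy-4,6-bis(methoxymethoxy)-3-(3-methylbut-2-enyl)phenyl]ethanone
Product: 21 1-[2-hydroxy-4,6-bis(methoxymethoxy)-3-(3-methylbut-2-enyl)phenyl]-2-(methoxymethoxy)ethanone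
Conditions: MOMCl (1.2 equiv), i-Pr2NEt, CH2Cl2, 0 °C
Reagents that add atoms: chloromethyl methyl ether, COCCl
Why: This acetal protection takes place at the primary alcohol, because the chelated and flanked phenol already resisted the same reagent in step 11.

Step 14
Reactants: 16 3,4-bis(methoxymethoxy)-2,6-bis(3-methylbut-2-enyl)benzoic acid; 21 1-[2-hydroxy-4,6-bis(methoxymethoxy)-3-(3-methylbut-2-enyl)phenyl]-2-(methoxymethoxy)ethanone
Product: 23 1-[3,4-bis(methoxymethoxy)-2,6-bis(3-methylbut-2-enyl)phenyl]-3-[2-hydroxy-4,6-bis(methoxymethoxy)-3-(3-methylbut-2-enyl)phenyl]-2-(methoxymethoxy)propane-1,3-dione, via acid chloride 22 (not isolated)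
Conditions: 16, 1-chloro-N,N,2-trimethylprop-1-en-1-amine, CH2Cl2, 0 °C, evaporation; 21, LiN(SiMe3)2 (3.2 equiv), THF, -78 °C, then 22 in THF, -78 °C → rt; AcOH
Reagents that add atoms: none
Why: In this one-flask variant of the Baker-Venkataraman diketone synthesis the phenoxide-enolate dianion is acylated at carbon by an aroyl chloride made under neutral conditions, any O-acylated material is carried to the same diketone by acyl shift under the excess base, and the new C2 centre is racemic and labile.

Step 15
Reactants: 23 the 1,3-diketone of step 14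
Product: 24 2-[3,4-bis(methoxymethoxy)-2,6-bis(3-methylbut-2-enyl)phenyl]-3,5,7-tris(methoxymethoxy)-8-(3-methylbut-2-enyl)-4H-chromen-4-one
Conditions: DBU, pyridine, 90 °C
Reagents that add atoms: none
Why: In this base-mediated cyclodehydration, known for 2-substituted o-hydroxyaryl 1,3-diketones, the only free phenoxide adds to the ring B carbonyl and water leaves by E1cB, and because no acid is present the other ortho MOM group stays on, which fixes the 8-prenyl regiochemistry and spares the prenyl groups.

Step 16
Reactants: 24 the pentakis-MOM flavonol of step 15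
Product: 25 petalostemumol G
Conditions: HCl (1.25 M in MeOH), MeOH-THF, 0 → 40 °C
Reagents that add atoms: none
Why: In this acid-catalysed transacetalisation each aryl or enol MOM acetal is exchanged with methanol to dimethoxymethane at a temperature at which trisubstituted alkenes are not yet protonated, the usual last step for C-prenylated flavonoids.

Compound list
1 | 3-bromofuran | Brc1ccoc1 | starting material
2 | 3-methoxyfuran | COc1ccoc1 | intermediate
3 | 2-lithio-3-methoxyfuran | [Li]c1occc1OC | intermediate
4 | (3-methoxyfuran-2-yl)trimethylsilane | COc1ccoc1[Si](C)(C)C | intermediate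
5 | prenyl bromide (1-bromo-3-methylbut-2-ene) | CC(C)=CCBr | starting material
6 | 5-lithio-3-methoxy-2-(trimethylsilyl)furan | [Li]c1cc(OC)c([Si](C)(C)C)o1 | intermediate
7 | [3-methoxy-5-(3-methylbut-2-enyl)furan-2-yl]trimethylsilane | COc1cc(CC=C(C)C)oc1[Si](C)(C)C | intermediate
8 | 4-methoxy-2-(3-methylbut-2-enyl)furan | COc1coc(CC=C(C)C)c1 | intermediate
9 | methyl propiolate | C#CC(=O)OC | starting material
10 | methyl 6-methylhept-5-en-2-ynoate | CC(C)=CCC#CC(=O)OC | intermediate
11 | methyl 5-methoxy-1,3-bis(3-methylbut-2-enyl)-7-oxabicyclo[2.2.1]hepta-2,5-diene-2-carboxylate (racemic, one enantiomer drawn) | COC1=C[C@]2(CC=C(C)C)O[C@H]1C(CC=C(C)C)=C2C(=O)OC | intermediate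
12 | methyl 3-hydroxy-4-methoxy-2,6-bis(3-methylbut-2-enyl)benzoate | COC(=O)c1c(CC=C(C)C)cc(OC)c(O)c1CC=C(C)C | intermediate
13 | methyl 4-methoxy-3-(methoxymethoxy)-2,6-bis(3-methylbut-2-enyl)benzoate | COCOc1c(OC)cc(CC=C(C)C)c(C(=O)OC)c1CC=C(C)C | intermediate
14 | 4-hydroxy-3-(methoxymethoxy)-2,6-bis(3-methylbut-2-enyl)benzoic acid | COCOc1c(O)cc(CC=C(C)C)c(C(=O)O)c1CC=C(C)C | intermediate
15 | methoxymethyl 3,4-bis(methoxymethoxy)-2,6-bis(3-methylbut-2-enyl)benzoate | COCOC(=O)c1c(CC=C(C)C)cc(OCOC)c(OCOC)c1CC=C(C)C | intermediate
16 | 3,4-bis(methoxymethoxy)-2,6-bis(3-methylbut-2-enyl)benzoic acid | COCOc1cc(CC=C(C)C)c(C(=O)O)c(CC=C(C)C)c1OCOC | intermediate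
17 | 2,4,6-trihydroxyacetophenone | CC(=O)c1c(O)cc(O)cc1O | starting material
18 | 1-[2,4,6-trihydroxy-3-(3-methylbut-2-enyl)phenyl]ethanone | CC(=O)c1c(O)cc(O)c(CC=C(C)C)c1O | intermediate
19 | 1-[2-hydroxy-4,6-bis(methoxymethoxy)-3-(3-methylbut-2-enyl)phenyl]ethanone | CC(=O)c1c(OCOC)cc(OCOC)c(CC=C(C)C)c1O | intermediate
20 | 2-hydroxy-1-[2-hydroxy-4,6-bis(methoxymethoxy)-3-(3-methylbut-2-enyl)phenyl]ethanone | O=C(CO)c1c(OCOC)cc(OCOC)c(CC=C(C)C)c1O | intermediate
21 | 1-[2-hydroxy-4,6-bis(methoxymethoxy)-3-(3-methylbut-2-enyl)phenyl]-2-(methoxymethoxy)ethanone | COCOCC(=O)c1c(OCOC)cc(OCOC)c(CC=C(C)C)c1O | intermediate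
22 | 3,4-bis(methoxymethoxy)-2,6-bis(3-methylbut-2-enyl)benzoyl chloride | COCOc1cc(CC=C(C)C)c(C(=O)Cl)c(CC=C(C)C)c1OCOC | intermediate
23 | 1-[3,4-bis(methoxymethoxy)-2,6-diprenylphenyl]-3-[2-hydroxy-4,6-bis(methoxymethoxy)-3-prenylphenyl]-2-(methoxymethoxy)propane-1,3-dione (racemic, C2 labile) | COCOC(C(=O)c1c(OCOC)cc(OCOC)c(CC=C(C)C)c1O)C(=O)c1c(CC=C(C)C)cc(OCOC)c(OCOC)c1CC=C(C)C | intermediate
24 | 2-[3,4-bis(methoxymethoxy)-2,6-diprenylphenyl]-3,5,7-tris(methoxymethoxy)-8-prenyl-4H-chromen-4-one | COCOc1c(-c2c(CC=C(C)C)cc(OCOC)c(OCOC)c2CC=C(C)C)oc2c(CC=C(C)C)c(OCOC)cc(OCOC)c2c1=O | intermediate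
25 | petalostemumol G | CC(C)=CCc1cc(O)c(O)c(CC=C(C)C)c1-c1oc2c(CC=C(C)C)c(O)cc(O)c2c(=O)c1O | target

Total step count: 16. Longest linear sequence: 11 steps (steps 1-4, 6-9, 14-16).

Steps most likely to fail

Step 6. The beta-alkyl ynoate may add too slowly. Cycloreversion, Lewis acid induced decomposition of the furan, or conjugate addition through the furan alpha carbon followed by proton loss instead of ring closure could then take over.
The fallback keeps the same two bonds but takes the dienophile to the aldehyde oxidation level. It sets out from 10 and 8 and comes back at 14.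
- i-Bu2AlH (CH2Cl2, -78 °C) should reduce 10 to 6-methylhept-5-en-2-yn-1-ol F1.
- MnO2 should oxidise this to 6-methylhept-5-en-2-ynal F2, a much stronger dienophile.
- F2 should take up 8 at or below room temperature without Lewis acid to give the 7-oxanorbornadiene-2-carbaldehyde F3, which should open on silica gel to 3-hydroxy-4-methoxy-2,6-diprenylbenzaldehyde F4.
- MOMCl and i-Pr2NEt should give 4-methoxy-3-(methoxymethoxy)-2,6-diprenylbenzaldehyde F5.
- Pinnick oxidation (NaClO2, NaH2PO4, large excess of 2-methylbut-2-ene) should give 4-methoxy-3-(methoxymethoxy)-2,6-diprenylbenzoic acid F6.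
- NaSEt in DMF then has only the aryl methyl ether left to cleave on the way to 14.

Step 14. The two ortho prenyl groups shield the acyl carbon. C-acylation may therefore stall, the amide base may consume the acid chloride, or acylation may stop at oxygen without acyl shift.
The fallback replaces the acyl electrophile by the far less hindered aldehyde and restores the oxidation level afterwards. It sets out from 16 and 21 and comes back at 23.
- LiAlH4 (THF, 0 °C → rt) should reduce 16 to [3,4-bis(methoxymethoxy)-2,6-diprenylphenyl]methanol F7.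
- MnO2 should give 3,4-bis(methoxymethoxy)-2,6-diprenylbenzaldehyde F8.
- The dianion of 21 (LiN(SiMe3)2, 2.2 equiv, THF, -78 °C) should add to F8 in an aldol reaction to give the beta-hydroxy ketone F9 as a mixture of diastereomers, whose two stereocentres do not persist: the carbinol centre is oxidised away and the other becomes the labile C2 of 23.
- Dess-Martin periodinane buffered with NaHCO3 should oxidise the benzylic carbinol to 23.

Step 16. The acid may protonate the prenyl double bonds. The freshly released C7 and C3' hydroxyls could then add to them (chroman ring closure), or methanol could add.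
The fallback avoids Brønsted acid by exchanging the acetals for silyl ethers. It sets out from 24 and comes back at 25.
- Me3SiOTf with an excess of 2,2'-bipyridyl (MeCN, 0 °C → rt) should convert the five MOM ethers into the pentakis(trimethylsilyl) ether F10, with the methoxymethyl groups transferred to the bipyridyl.
- Water or KF in MeOH at neutral pH should then release 25.

Further compounds
F1 | step 6 | 6-methylhept-5-en-2-yn-1-ol | CC(C)=CCC#CCO
F2 | step 6 | 6-methylhept-5-en-2-ynal | CC(C)=CCC#CC=O
F3 | step 6 | 5-methoxy-1,3-bis(3-methylbut-2-enyl)-7-oxabicyclo[2.2.1]hepta-2,5-diene-2-carbaldehyde (racemic, one enantiomer drawn) | COC1=C[C@]2(CC=C(C)C)O[C@H]1C(CC=C(C)C)=C2C=O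
F4 | step 6 | 3-hydroxy-4-methoxy-2,6-bis(3-methylbut-2-enyl)benzaldehyde | COc1cc(CC=C(C)C)c(C=O)c(CC=C(C)C)c1O
F5 | step 6 | 4-methoxy-3-(methoxymethoxy)-2,6-bis(3-methylbut-2-enyl)benzaldehyde | COCOc1c(OC)cc(CC=C(C)C)c(C=O)c1CC=C(C)C
F6 | step 6 | 4-methoxy-3-(methoxymethoxy)-2,6-bis(3-methylbut-2-enyl)benzoic acid | COCOc1c(OC)cc(CC=C(C)C)c(C(=O)O)c1CC=C(C)C
F7 | step 14 | [3,4-bis(methoxymethoxy)-2,6-bis(3-methylbut-2-enyl)phenyl]methanol | COCOc1cc(CC=C(C)C)c(CO)c(CC=C(C)C)c1OCOC
F8 | step 14 | 3,4-bis(methoxymethoxy)-2,6-bis(3-methylbut-2-enyl)benzaldehyde | COCOc1cc(CC=C(C)C)c(C=O)c(CC=C(C)C)c1OCOC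
F9 | step 14 | 3-[3,4-bis(methoxymethoxy)-2,6-diprenylphenyl]-3-hydroxy-1-[2-hydroxy-4,6-bis(methoxymethoxy)-3-prenylphenyl]-2-(methoxymethoxy)propan-1-one (mixture of diastereomers) | COCOC(C(=O)c1c(OCOC)cc(OCOC)c(CC=C(C)C)c1O)C(O)c1c(CC=C(C)C)cc(OCOC)c(OCOC)c1CC=C(C)C
F10 | step 16 | 2-[2,6-diprenyl-3,4-bis(trimethylsilyloxy)phenyl]-8-prenyl-3,5,7-tris(trimethylsilyloxy)-4H-chromen-4-one | C[Si](C)(C)Oc1c(-c2c(CC=C(C)C)cc(O[Si](C)(C)C)c(O[Si](C)(C)C)c2CC=C(C)C)oc2c(CC=C(C)C)c(O[Si](C)(C)C)cc(O[Si](C)(C)C)c2c1=O
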